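## Analysis of the target

The target is a 3,3''-biflavanone: two 5-hydroxy-2-(4-methoxyphenyl)chroman-4-one units (each with rings A, C and B) are joined by the C3–C3'' single bond, one carrying a free 7-hydroxyl and the other a 7''-methoxyl. The four stereocentres C2, C3, C3'' and C2'' are contiguous and all S. In each ring C this puts the 2-aryl group and the C3–C3'' bond on the same face (H2 and H3 cis; the trans isomer would be 2S,3R), and the two halves have the same sense, so the core is twofold-symmetric and only the 7''-O-methyl group breaks the symmetry. The cis arrangement is the fragile one: H3 and H3'' are α to the C4 ketones and can epimerise to the trans series, the same enolates can expel O1 from C2 (chalcone opening), and the 4-methoxybenzylic C2–O1 bond ionises in strong acid. The free phenols and the need to methylate one of two equivalent 7-hydroxyls add a chemoselectivity problem. The difficulty is therefore to build a twofold-symmetric stereotetrad with two cis-2,3 relationships and to add two phloroglucinol rings with as little exposure of C3 to equilibrating conditions as possible. The plan rests on the fact that each ring A is an acylphloroglucinol, oxygenated at C5, C7 and C8a and acylated at C4a, which is the Claisen folding pattern of a triketide chain C5–C6–C7–C8–C8a–C4a. A 2,3-dihydro-4-pyranone ring C can hold that chain in masked form with O1 already on C8a.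

## Retrosynthetic reasoning

14 back to 13. The O–CH3 bond at C7'' is cut last. Compound 13 is the twofold-symmetric tetraphenol; its two 7-hydroxyls are homotopic and much more acidic than the chelated 5-hydroxyls. Cutting here keeps every earlier intermediate symmetric, at the price of a statistical mono-methylation in the last step.

13 back to 12. Both rings A are opened at C4a–C5 and C4a''–C5'' (retro-Claisen). Compound 12 is the 3,3'-bi(2-aryl-2,3-dihydro-4-pyranone) with a 4-methoxy-2,4-dioxobutyl chain on each C8a. This cut is chosen because all four stereocentres and both O1–C2 bonds are already in place in 12, no aromatic building block is needed, and the oxygen pattern of ring A follows from the chain. The forward reaction must make the ring carbon C4a, not the chain methylene C6, the nucleophile, and must not enolise C3.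

12 back to 9 and 10. The C8–C7 bonds are cut. Compound 9 is the same bipyranone with a methyl group on each C8a, and 10 is the half-ester chloride of malonic acid, needed once per half. Closing ring C by acid cyclodehydration with the whole chain already attached was rejected. The C2 hydroxyl would then be δ to C8a but also γ to the C4'' ketone of the other half, so five-ring closure across the halves (the connectivity of 6) and 4-pyranone formation within the chain would compete with the wanted six-ring closure. Making ring C first and lengthening the chain afterwards removes that choice. The forward reaction must enolise the C8a methyl group and not H3 (through 11), and must acylate on carbon.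

9 back to 8. The O1–C8a bonds are cut. Compound 8 is the bis(β-hydroxy ynone). With an alkyne at C4a≡C8a the hydroxyl has only one productive reaction, 6-endo addition to C8a; a hemiketal with the other ketone can form but cannot dehydrate. The C2–O bond is never broken, so the syn relationship of hydroxyl and branch in 8 becomes the cis-2,3 relationship of ring C.

8 back to 6 and 7. The C4–C4a and C4''–C4a'' bonds are cut. Compound 6 is the exo,exo dilactone, whose carbonyl carbons are C4 and C4'' and whose ring oxygens are the future O1 atoms; 7 is the propynyl anion that brings C4a, C8a and C8, one molecule per lactone. A lactone is a mono-acylating agent at low temperature, and only acyl C–O bonds are broken.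

6 back to 5. The two benzylic C2–O bonds are cut back to C–H. Compound 5 is (2R,3R)-2,3-bis(4-methoxybenzyl)succinic acid. An aryl group that is exo in the dilactone (cis to the bridgehead hydrogen) is cis to the C3–C3'' bond once ring C is closed, so 6 maps onto the cis,cis target. Only C3 and C3'' need reagent control: the bicycle can only be cis-fused, and the aryl groups take the convex face.

5 back to 4, 3, 1 and 2. The C3–C3'' bond is cut. Oxidative homocoupling of the enolate of imide 3 joins two identical molecules, and the oxazolidinone auxiliary 2 sets both new centres in the same sense, which gives the twofold-symmetric R,R dimer 4; hydrolysis gives 5. Acid 1 and auxiliary 2 are commercial.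

## Alternatives that were turned down

Alternative 1: The disconnection is at the two carbinol C–H bonds and the two lactone C–O bonds of the dilactone A1, which is the same compound as 6. In the forward step a chiral divalent ruthenium diamine transfer-hydrogenation catalyst would reduce both aryl ketones of the epimerising diaroylsuccinate A2 under dynamic kinetic resolution, and each carbinol would lactonise onto the remote ester.
- For it: A2 is one oxidative dimerisation away from the commercial β-keto ester A3, so A1 would be reached in two steps against four here, and the catalyst would reduce both halves in the same sense. On step economy it is stronger.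
- Against it: the syn or anti sense at C3 is not secured, because the α-carbon carries an ester and a branched succinate residue, and hydride delivery anti to the ester would give the anti product (endo aryl, trans-flavanone series). After the first reduction and lactonisation the second labile centre sits in an α-acyl lactone with a different bias. The 1,4-diketone can also cyclodehydrate to a furan in the acidic formate medium.
- Comparison: it ends at A1 and leaves rings A and C open, so it is a route to 6 and not to 14. The chosen route sets only C3 and C3'' with a reagent, by a coupling whose sense is known for this imide class, and lets the benzylic centres follow. If the reduction proved syn-selective it could replace steps 1 to 4.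

Alternative 2: The disconnection is at the C2–aryl and C2''–aryl bonds. A chiral divalent palladium catalyst would add the arylboronic acid A4 to C2 and then C2'' of the unsymmetrical 3,3'-bichromone A5, giving the tri-O-benzyl ether A6 of the target.
- For it: rings A and C exist from the start, and the 7''-methoxyl is already distinguished from the benzyl ethers, so no statistical methylation is needed. On that point it is stronger. Asymmetric conjugate arylation of chromones is known.
- Against it: C3 and C3'' are set by protonation of enolates, not by the catalyst. The cis product needs kinetic protonation anti to the new aryl group twice, and it can epimerise to trans under the hot protic conditions. A5 is a hindered, electron-rich acceptor with a peri 5-benzyloxy group, the second addition meets two existing stereocentres, and A5 itself needs a cross-coupling of two different chromones.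
- Comparison: the chosen route fixes all four centres on an sp3 framework before any ring C exists and pays with the statistical last step.

Alternative 3: The disconnection is at O1–C8a and C4–C4a of both rings C. Each alkoxide of the bis(hydroxy Weinreb amide) A7 would add to the fluoride-generated aryne A8, and each resulting aryl anion would acylate the neighbouring amide, giving the tetra-O-benzyl ether A9.
- For it: from the dilactone 6 it would reach the full skeleton in two steps plus hydrogenolysis, which is shorter than steps 5 to 8 here. The regiochemistry of addition to A8 (oxygen adds distal to the flanking benzyloxy group) is the natural one.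
- Against it: each alkoxide of A7 is γ to the other amide, and lactonisation back towards 6 is intramolecular while capture of A8 is bimolecular. Each aryl anion must attack a hindered α-branched amide before it is protonated, and this must happen twice. Generating A8 requires a multi-step preparation of its own, and the statistical methylation remains.
- Comparison: both key steps are unprecedented. The chosen one is intramolecular, made irreversible by aromatisation, has its regiochemistry fixed by ring C, and uses no aromatic building block for ring A.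

Key step: step 8

Remark: flavanone atom numbers (C2 to C8a, doubly primed for the second half) are used for the corresponding atoms of all intermediates; prop-1-yn-1-yllithium and methyl 3-chloro-3-oxopropanoate are taken as commercial.

Remark: steps 2, 5 and 7 each take up two molecules of one component; one stands on the Reactants line and the second is entered under "Reagents that add atoms".

Step 1
Reactants: 1 3-(4-methoxyphenyl)propanoic acid; 2 (4S)-4-(propan-2-yl)-1,3-oxazolidin-2-one
Product: 3 (4S)-3-[3-(4-methoxyphenyl)propanoyl]-4-(propan-2-yl)-1,3-oxazolidin-2-one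
Conditions: t-BuCOCl, Et3N, THF, −20 °C; then 2, LiCl, 25 °C
Reagents that add atoms: none
Why: N-acylation of the oxazolidinone through the pivaloyl mixed anhydride with LiCl/Et3N, the standard way to attach this auxiliary; no stereocentre is formed.

Step 2
Reactants: 3 (4S)-3-[3-(4-methoxyphenyl)propanoyl]-4-(propan-2-yl)-1,3-oxazolidin-2-one
Product: 4 (2R,3R)-2,3-bis[(4-methoxyphenyl)methyl]-1,4-bis[(4S)-2-oxo-4-(propan-2-yl)-1,3-oxazolidin-3-yl]butane-1,4-dione
Conditions: LiN(iPr)2 (1.1 equiv), THF, −78 °C; then TiCl4 (1.0 equiv), −78 → 0 °C
Reagents that add atoms: second molecule of imide 3 (homocoupling partner), COc1ccc(CCC(=O)N2[C@@H](C(C)C)COC2=O)cc1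
Why: Oxidative homocoupling of an N-acyl oxazolidinone enolate, known for 3-arylpropanoyl imides: two molecules of 3 are enolised, the chelated Z-enolates are oxidised by tetravalent titanium (which becomes trivalent) and the two α-carbons join with loss of two hydrogens. Each new centre is set by the auxiliary, the partner approaching the enolate face opposite the 4-isopropyl group, which should give the R,R dimer from the 4S auxiliary.

Step 3
Reactants: 4 (2R,3R)-2,3-bis[(4-methoxyphenyl)methyl]-1,4-bis[(4S)-2-oxo-4-(propan-2-yl)-1,3-oxazolidin-3-yl]butane-1,4-dione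
Product: 5 (2R,3R)-2,3-bis[(4-methoxyphenyl)methyl]butanedioic acid
Conditions: LiOH, H2O2, THF/H2O, 0 °C; Na2SO3; HCl
Reagents that add atoms: hydrogen peroxide (as LiOOH), OO
Why: Hydroperoxide cleaves the exocyclic imide carbonyls selectively (standard auxiliary removal) and supplies the carboxyl OH oxygens; the α-centres are not enolised at 0 °C and auxiliary 2 is recovered.

Step 4
Reactants: 5 (2R,3R)-2,3-bis[(4-methoxyphenyl)methyl]butanedioic acid
Product: 6 (1S,2S,5S,6S)-2,6-bis(4-methoxyphenyl)-3,7-dioxabicyclo[3.3.0]octane-4,8-dione (exo,exo dilactone)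
Conditions: DDQ (2.5 equiv), AcOH, 50 °C
Reagents that add atoms: none
Why: Dehydrogenative benzylic lactonisation: the quinone abstracts hydride from each 4-methoxybenzylic CH2 and the cation is captured by the γ-carboxyl group (5-exo). The first closure should place the aryl group trans to the neighbouring carboxyl, the second can only give the cis-fused bicycle with its aryl group on the convex face, and the ionisable benzylic C–O bonds let any endo isomer drain to the exo,exo compound. C2 and C2'' are thus set by the fixed C3 and C3'' centres (substrate control).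

Step 5
Reactants: 6 (1S,2S,5S,6S)-2,6-bis(4-methoxyphenyl)-3,7-dioxabicyclo[3.3.0]octane-4,8-dione; 7 prop-1-yn-1-yllithium
Product: 8 (5S,6S)-5,6-bis[(S)-hydroxy(4-methoxyphenyl)methyl]deca-2,8-diyne-4,7-dione
Conditions: 7 (2.4 equiv), THF, −78 °C; AcOH, −78 °C
Reagents that add atoms: second molecule of prop-1-yn-1-yllithium 7 (one per lactone), [Li]C#CC
Why: Alkynylation of a lactone to a hydroxy ynone, once at each lactone carbonyl: a lithium acetylide adds only once because the tetrahedral adduct persists as a lactol alkoxide until the cold quench. Only acyl C–O bonds break, so C2, C3, C3'' and C2'' are untouched; 8 may rest partly as the bicyclic bis-hemiketal, which feeds step 6 through the open form.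

Step 6
Reactants: 8 (5S,6S)-5,6-bis[(S)-hydroxy(4-methoxyphenyl)methyl]deca-2,8-diyne-4,7-dione
Product: 9 (2S,2'S,3S,3'S)-2,2'-bis(4-methoxyphenyl)-6,6'-dimethyl-2,2',3,3'-tetrahydro-4H,4'H-[3,3'-bipyran]-4,4'-dione
Conditions: Ph3PAuCl (5 mol%), AgOTf (5 mol%), CH2Cl2, 25 °C
Reagents that add atoms: none
Why: Cationic monovalent gold activates each ynone for 6-endo-dig attack of its own β-hydroxyl on C8a (hydroalkoxylation of β-hydroxy ynones, a known route to 2,3-dihydro-4-pyranones). The C2–O bond stays intact and C3 is not enolised, so the syn relationship in 8 becomes 2,3-cis. The five-ring hemiketal with the other ketone is only a reversible resting state, because an alkynyl hemiketal cannot dehydrate to a conjugated enol ether.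

Step 7
Reactants: 9 (2S,2'S,3S,3'S)-2,2'-bis(4-methoxyphenyl)-6,6'-dimethyl-2,2',3,3'-tetrahydro-4H,4'H-[3,3'-bipyran]-4,4'-dione; 10 methyl 3-chloro-3-oxopropanoate
Product: 12 dimethyl 4,4'-[(2S,2'S,3S,3'S)-2,2'-bis(4-methoxyphenyl)-4,4'-dioxo-3,3',4,4'-tetrahydro-2H,2'H-[3,3'-bipyran]-6,6'-diyl]bis(3-oxobutanoate), via bis(trimethylsilyl dienol ether) 11 (not isolated)
Conditions: TMSOTf, Et3N, CH2Cl2, −78 °C; pentane, filtration; then 10 (2.2 equiv), CH2Cl2, −78 → 0 °C; aq. NaHCO3
Reagents that add atoms: second molecule of methyl 3-chloro-3-oxopropanoate 10 (one per methyl group), COC(=O)CC(Cl)=O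
Why: Soft enolisation of the vinylogous ester should remove a proton from the unhindered C8a methyl group and not the tertiary, flanked H3, giving the exocyclic 2-alkoxy-4-silyloxy diene 11 (known for 6-methyl-dihydropyranones). Each terminal carbon C8, activated by both O1 and the silyloxy group, is then C-acylated by one molecule of the acid chloride (vinylogous Mukaiyama-type acylation of a silyloxy diene) with loss of chlorotrimethylsilane, which restores the pyranone and forms C8–C7.

Step 8
Reactants: 12 dimethyl 4,4'-[(2S,2'S,3S,3'S)-2,2'-bis(4-methoxyphenyl)-4,4'-dioxo-3,3',4,4'-tetrahydro-2H,2'H-[3,3'-bipyran]-6,6'-diyl]bis(3-oxobutanoate)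
Product: 13 (2S,2'S,3S,3'S)-5,5',7,7'-tetrahydroxy-2,2'-bis(4-methoxyphenyl)-[3,3'-bichromane]-4,4'-dione
Conditions: Mg(OCH3)2 (8 equiv), CH3OH/THF, 0 → 25 °C; cold 1 M HCl to pH 4
Reagents that add atoms: none
Why: Proposed new method: Mg(OCH3)2 deprotonates each side chain at C8, giving a magnesium-chelated cross-conjugated dienolate with charge on C8 and C4a; C4a adds to the C5 ester carbonyl, methoxide leaves and two enolisations aromatise the ring to the 5,7-dihydroxy pattern. The closest known reactions are the Mg(OCH3)2-mediated Claisen cyclisation of open-chain 3,5,7-triketo esters to acylphloroglucinols and base-induced cyclisations of 4-pyranone-masked polyketide chains. Each ring A closes in a 6-(enolendo)-exo-trig mode through C4a, C8a, C8, C7, C6 and C5, and the two closures are independent. No stereocentre is formed; C2, C3, C2'' and C3'' are only carried through. The step needs Claisen folding (C4a to C5) and not aldol folding (C6 to C4): O1 locks the C4a=C8a double bond with C8 trans to C4, so the C6 carbanion cannot reach the C4 carbonyl, and with O1 on C8a there is no enol oxygen for 2-pyranone formation. It also needs the cis C2/C3 relationship to survive: the C8 and C6 protons are far more acidic than H3, and the weakly basic, chelating reagent at 0–25 °C should not enolise C4 towards C3 or trigger O1–C2 β-elimination. Once a ring is aromatic, the 5-oxido–Mg–carbonyl chelate and the 7-phenoxide lower the acidity of H3 further. Aromatisation makes each closure irreversible, so a small equilibrium share of the reactive enolate is enough.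

Step 9
Reactants: 13 (2S,2'S,3S,3'S)-5,5',7,7'-tetrahydroxy-2,2'-bis(4-methoxyphenyl)-[3,3'-bichromane]-4,4'-dione
Product: 14 (2S,3S)-3-[(2S,3S)-5-hydroxy-7-methoxy-2-(4-methoxyphenyl)-4-oxo-3,4-dihydro-2H-chromen-3-yl]-5,7-dihydroxy-2-(4-methoxyphenyl)-2,3-dihydro-4H-chromen-4-one
Conditions: TMSCHN2 (1.0 equiv), CH3OH/toluene, 0 → 25 °C
Reagents that add atoms: trimethylsilyldiazomethane, C[Si](C)(C)C=[N+]=[N-]
Why: Diazoalkane O-methylation follows acidity: the 7-hydroxyls react and the chelated 5-hydroxyls do not. The two 7-hydroxyls of 13 are homotopic, so one equivalent should give a statistical mixture from which 14 is separated and 13 recycled; the neutral conditions leave C3 and the O1–C2 bond alone.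

Compound list

1 | 3-(4-methoxyphenyl)propanoic acid | COc1ccc(CCC(=O)O)cc1 | starting material
2 | (4S)-4-(propan-2-yl)-1,3-oxazolidin-2-one | CC(C)[C@H]1COC(=O)N1 | starting material
3 | (4S)-3-[3-(4-methoxyphenyl)propanoyl]-4-(propan-2-yl)-1,3-oxazolidin-2-one | COc1ccc(CCC(=O)N2[C@@H](C(C)C)COC2=O)cc1 | intermediate
4 | (2R,3R)-2,3-bis[(4-methoxyphenyl)methyl]-1,4-bis[(4S)-2-oxo-4-(propan-2-yl)-1,3-oxazolidin-3-yl]butane-1,4-dione | COc1ccc(C[C@@H](C(=O)N2[C@@H](C(C)C)COC2=O)[C@@H](Cc2ccc(OC)cc2)C(=O)N2[C@@H](C(C)C)COC2=O)cc1 | intermediate
5 | (2R,3R)-2,3-bis[(4-methoxyphenyl)methyl]butanedioic acid | COc1ccc(C[C@@H](C(=O)O)[C@@H](Cc2ccc(OC)cc2)C(=O)O)cc1 | intermediate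
6 | (1S,2S,5S,6S)-2,6-bis(4-methoxyphenyl)-3,7-dioxabicyclo[3.3.0]octane-4,8-dione (exo,exo) | COc1ccc([C@H]2OC(=O)[C@H]3[C@@H]2C(=O)O[C@@H]3c2ccc(OC)cc2)cc1 | intermediate
7 | prop-1-yn-1-yllithium | [Li]C#CC | starting material
8 | (5S,6S)-5,6-bis[(S)-hydroxy(4-methoxyphenyl)methyl]deca-2,8-diyne-4,7-dione | COc1ccc(cc1)[C@@H](O)[C@@H](C(=O)C#CC)[C@H](C(=O)C#CC)[C@H](O)c1ccc(OC)cc1 | intermediate
9 | (2S,2'S,3S,3'S)-2,2'-bis(4-methoxyphenyl)-6,6'-dimethyl-2,2',3,3'-tetrahydro-4H,4'H-[3,3'-bipyran]-4,4'-dione | COc1ccc([C@H]2OC(C)=CC(=O)[C@H]2[C@@H]2C(=O)C=C(C)O[C@@H]2c2ccc(OC)cc2)cc1 | intermediate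
10 | methyl 3-chloro-3-oxopropanoate | COC(=O)CC(Cl)=O | starting material
11 | (2S,2'S,3S,3'S)-2,2'-bis(4-methoxyphenyl)-6,6'-dimethylidene-4,4'-bis(trimethylsilyloxy)-3,3',6,6'-tetrahydro-2H,2'H-3,3'-bipyran | COc1ccc([C@H]2OC(=C)C=C(O[Si](C)(C)C)[C@H]2[C@@H]2C(O[Si](C)(C)C)=CC(=C)O[C@@H]2c2ccc(OC)cc2)cc1 | intermediate
12 | dimethyl 4,4'-[(2S,2'S,3S,3'S)-2,2'-bis(4-methoxyphenyl)-4,4'-dioxo-3,3',4,4'-tetrahydro-2H,2'H-[3,3'-bipyran]-6,6'-diyl]bis(3-oxobutanoate) | COc1ccc([C@H]2OC(CC(=O)CC(=O)OC)=CC(=O)[C@H]2[C@@H]2C(=O)C=C(CC(=O)CC(=O)OC)O[C@@H]2c2ccc(OC)cc2)cc1 | intermediate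
13 | (2S,2'S,3S,3'S)-5,5',7,7'-tetrahydroxy-2,2'-bis(4-methoxyphenyl)-[3,3'-bichromane]-4,4'-dione | COc1ccc([C@H]2Oc3cc(O)cc(O)c3C(=O)[C@H]2[C@@H]2C(=O)c3c(O)cc(O)cc3O[C@@H]2c2ccc(OC)cc2)cc1 | intermediate
14 | (2S,3S)-3-[(2S,3S)-5-hydroxy-7-methoxy-2-(4-methoxyphenyl)-4-oxo-3,4-dihydro-2H-chromen-3-yl]-5,7-dihydroxy-2-(4-methoxyphenyl)-2,3-dihydro-4H-chromen-4-one | COc1ccc([C@H]2Oc3cc(O)cc(O)c3C(=O)[C@H]2[C@@H]2C(=O)c3c(O)cc(OC)cc3O[C@@H]2c2ccc(OC)cc2)cc1 | target

Total step count: 9. Longest linear sequence: 9 steps (1 to 14 through 3, 4, 5, 6, 8, 9, 12 and 13).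

Least certain steps

Step 8 (key step). The most likely failure is loss of the cis C2/C3 relationship, by enolisation at C3 or by β-elimination of O1 from C2, either in 12 or in the product phenoxide. The other risk is stalling after deprotonation at C6, because the β-keto ester enolate shields the ester from attack by C4a. The fallback uses known chemistry and brings in rings A as finished arenes; it sets out from 6 and returns at 13. Dilactone 6 is opened at −78 °C, as in step 5, with 2,4-bis(benzyloxy)-6-fluorophenyllithium (from the aryl bromide and n-BuLi), giving the bis(β-hydroxy aryl ketone) F1. Cs2CO3 in DMF then closes both rings C by intramolecular SNAr displacement of the fluoride ortho to the ketone, which forms O1–C8a with retention at C2 and gives the tetra-O-benzyl ether F2 (identical with A9). Hydrogenolysis (H2, Pd/C, EtOAc) gives 13.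

Step 7. The most likely failure is silylation-induced enolisation at C3 instead of at the methyl group, which would erase the C3 configuration, or opening of the O-silylated ring at the 4-methoxybenzylic O1–C2 bond. O-acylation in place of C8-acylation is the third risk. The fallback carries C8 and C7 in the alkyne; it sets out from 6 and returns at 12. Dilactone 6 is treated at −78 °C with the lithium acetylide of 4,4-diethoxybut-1-yne to give the bis(hydroxy ynone) acetal F3. Ph3PAuCl/AgOTf cyclises it as in step 6 to the bis(2,2-diethoxyethyl)bipyranone F4, and mild aqueous acid frees the dialdehyde F5. Roskamp homologation with methyl diazoacetate and catalytic SnCl2 then gives 12.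

Step 4. The most likely failure is incomplete hydride abstraction from the second, now electron-poorer, benzylic position. The other risk is proton loss from the benzylic cation to an arylidene succinate, which would destroy C3. The fallback changes from hydride abstraction to radical halogenation; it sets out from 5 and returns at 6. Diacid 5 is esterified (TMSCHN2) to the dimethyl ester F6. NBS with dibenzoyl peroxide in PhCF3 at 80 °C gives the bis(benzylic bromide) F7 as an epimer mixture. On warming, each ester carbonyl oxygen displaces bromide and loses bromomethane, and the ionising benzylic centres settle in the exo,exo dilactone 6.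

Step 5. The most likely failure is deprotonation of the bridgehead C–H next to a lactone carbonyl followed by elimination of the carboxylate from C2. A second acetylide addition to a liberated ynone is the other risk. The fallback separates ring opening from C–C bond formation; it sets out from 6 and returns at 8. Dilactone 6 is opened with the aluminium amide from Al(CH3)3 and N,O-dimethylhydroxylamine hydrochloride to give the bis(hydroxy Weinreb amide) F8. Its dialkoxide is treated with excess CH3C≡CMgBr in THF at 0 °C to give 8; the chelated tetrahedral intermediate excludes over-addition, and an alkoxide on C2 cannot be eliminated.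

Further compounds

F1 | step 8 | (2S,3S)-1,4-bis[2,4-bis(benzyloxy)-6-fluorophenyl]-2,3-bis[(S)-hydroxy(4-methoxyphenyl)methyl]butane-1,4-dione | COc1ccc(cc1)[C@@H](O)[C@@H](C(=O)c1c(F)cc(OCc2ccccc2)cc1OCc1ccccc1)[C@H](C(=O)c1c(F)cc(OCc2ccccc2)cc1OCc1ccccc1)[C@H](O)c1ccc(OC)cc1
F2 | step 8 | (2S,2'S,3S,3'S)-5,5',7,7'-tetrakis(benzyloxy)-2,2'-bis(4-methoxyphenyl)-[3,3'-bichromane]-4,4'-dione | COc1ccc([C@H]2Oc3cc(OCc4ccccc4)cc(OCc4ccccc4)c3C(=O)[C@H]2[C@@H]2C(=O)c3c(OCc4ccccc4)cc(OCc4ccccc4)cc3O[C@@H]2c2ccc(OC)cc2)cc1
F3 | step 7 | (6S,7S)-1,1,12,12-tetraethoxy-6,7-bis[(S)-hydroxy(4-methoxyphenyl)methyl]dodeca-3,9-diyne-5,8-dione | COc1ccc(cc1)[C@@H](O)[C@@H](C(=O)C#CCC(OCC)OCC)[C@H](C(=O)C#CCC(OCC)OCC)[C@H](O)c1ccc(OC)cc1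
F4 | step 7 | (2S,2'S,3S,3'S)-6,6'-bis(2,2-diethoxyethyl)-2,2'-bis(4-methoxyphenyl)-2,2',3,3'-tetrahydro-4H,4'H-[3,3'-bipyran]-4,4'-dione | COc1ccc([C@H]2OC(CC(OCC)OCC)=CC(=O)[C@H]2[C@@H]2C(=O)C=C(CC(OCC)OCC)O[C@@H]2c2ccc(OC)cc2)cc1
F5 | step 7 | 2,2'-[(2S,2'S,3S,3'S)-2,2'-bis(4-methoxyphenyl)-4,4'-dioxo-3,3',4,4'-tetrahydro-2H,2'H-[3,3'-bipyran]-6,6'-diyl]diacetaldehyde | COc1ccc([C@H]2OC(CC=O)=CC(=O)[C@H]2[C@@H]2C(=O)C=C(CC=O)O[C@@H]2c2ccc(OC)cc2)cc1
F6 | step 4 | dimethyl (2R,3R)-2,3-bis[(4-methoxyphenyl)methyl]butanedioate | COc1ccc(C[C@@H](C(=O)OC)[C@@H](Cc2ccc(OC)cc2)C(=O)OC)cc1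
F7 | step 4 | dimethyl (2R,3R)-2,3-bis[bromo(4-methoxyphenyl)methyl]butanedioate (benzylic epimers) | COc1ccc(C(Br)[C@@H](C(=O)OC)[C@@H](C(Br)c2ccc(OC)cc2)C(=O)OC)cc1
F8 | step 5 | (2S,3S)-2,3-bis[(S)-hydroxy(4-methoxyphenyl)methyl]-N1,N4-dimethoxy-N1,N4-dimethylbutanediamide | COc1ccc(cc1)[C@@H](O)[C@@H](C(=O)N(C)OC)[C@H](C(=O)N(C)OC)[C@H](O)c1ccc(OC)cc1
A1 | alternative 1 | (1S,2S,5S,6S)-2,6-bis(4-methoxyphenyl)-3,7-dioxabicyclo[3.3.0]octane-4,8-dione (identical with 6) | COc1ccc([C@H]2OC(=O)[C@H]3[C@@H]2C(=O)O[C@@H]3c2ccc(OC)cc2)cc1
A2 | alternative 1 | dimethyl 2,3-bis(4-methoxybenzoyl)butanedioate (epimerising mixture) | COC(=O)C(C(=O)c1ccc(OC)cc1)C(C(=O)OC)C(=O)c1ccc(OC)cc1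
A3 | alternative 1 | methyl 3-(4-methoxyphenyl)-3-oxopropanoate | COc1ccc(C(=O)CC(=O)OC)cc1
A4 | alternative 2 | (4-methoxyphenyl)boronic acid | COc1ccc(B(O)O)cc1
A5 | alternative 2 | 5,5',7-tris(benzyloxy)-7'-methoxy-4H,4'H-[3,3'-bichromene]-4,4'-dione | O=c1c(coc2cc(OCc3ccccc3)cc(OCc3ccccc3)c12)-c1coc2cc(OC)cc(OCc3ccccc3)c2c1=O
A6 | alternative 2 | (2S,3S)-5,7-bis(benzyloxy)-3-[(2S,3S)-5-(benzyloxy)-7-methoxy-2-(4-methoxyphenyl)-4-oxo-3,4-dihydro-2H-chromen-3-yl]-2-(4-methoxyphenyl)-2,3-dihydro-4H-chromen-4-one | COc1ccc([C@H]2Oc3cc(OCc4ccccc4)cc(OCc4ccccc4)c3C(=O)[C@H]2[C@@H]2C(=O)c3c(OCc4ccccc4)cc(OC)cc3O[C@@H]2c2ccc(OC)cc2)cc1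
A7 | alternative 3 | (2S,3S)-2,3-bis[(S)-hydroxy(4-methoxyphenyl)methyl]-N1,N4-dimethoxy-N1,N4-dimethylbutanediamide | COc1ccc(cc1)[C@@H](O)[C@@H](C(=O)N(C)OC)[C@H](C(=O)N(C)OC)[C@H](O)c1ccc(OC)cc1
A8 | alternative 3 | 3,5-bis(benzyloxy)benzyne (1,2-didehydro-3,5-bis(benzyloxy)benzene) | C1#CC(OCc2ccccc2)=CC(OCc2ccccc2)=C1
A9 | alternative 3 | (2S,2'S,3S,3'S)-5,5',7,7'-tetrakis(benzyloxy)-2,2'-bis(4-methoxyphenyl)-[3,3'-bichromane]-4,4'-dione | COc1ccc([C@H]2Oc3cc(OCc4ccccc4)cc(OCc4ccccc4)c3C(=O)[C@H]2[C@@H]2C(=O)c3c(OCc4ccccc4)cc(OCc4ccccc4)cc3O[C@@H]2c2ccc(OC)cc2)cc1
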